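## Retrosynthetic overview

1. Target 35 comes from macrocyclic carbinol 33 by oxidation at C8 and desilylation; the 11-membered ring is closed last by a Nozaki–Hiyama–Kishi reaction (C8–C9) of enal/vinyl iodide 32.
2. 32 comes from seven-membered lactone 25: reduction to the lactol, Wittig olefination (C9=C10 as a (Z)-2-iodoenoate), senecioylation of the C4 hydroxyl, unmasking of the C8 aldehyde.
3. 25 comes from a ring-expanding Claisen rearrangement of 2-methylene-1,3-dioxolane 24 (made from cyclic carbonate 23); this forms C1–C11, the quaternary centre C1 and the cis C2=C3 bond.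
4. 23 comes from aldehyde 17 plus (Z)-alkenyl iodide 6 (chelation control sets C3), 17 from ketone 10 plus alkyne 11 (chelation control sets C5), and 10 from methyl (S)-glycerate acetonide 7 (supplies C4).
5. Ring order: 1,3-dioxolan-2-one (step 10), then oxepinone (step 11), then cycloundecatriene (step 18).

Assumption: C1–C11 are the ring carbons of the target counted from the quaternary carbon C1 through C4 (ester carbinol), C5 (tertiary carbinol) and C8 (ketone) to the ring CH2 C11; acetal-carbon epimers (8–10, 13, 14), lactol anomers (26) and C8 epimers (33) are carried as mixtures because those centres are destroyed later.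

## Route

Step 1
Reactants: 1 5-bromo-2-methylpent-2-ene; 2 propyne
Product: 6 (1Z)-1-iodo-2,6-dimethylhepta-1,5-diene, via homoprenylmagnesium bromide 3 (not isolated), via homoprenylcopper 4 (not isolated), via alkenylcopper 5 (not isolated)
Conditions: Mg, Et2O; CuBr·SMe2, Et2O/Me2S, −45 °C; 2, −25 °C; I2, THF, −78 → 0 °C
Reagents that add atoms: iodine, II
Why: Normant carbocupration adds the homoprenyl–copper bond syn across propyne (alkyl to the internal carbon) and iodinolysis of the alkenylcopper goes with retention, so iodine ends cis to the homoprenyl chain.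

Step 2
Reactants: 7 methyl (4S)-2,2-dimethyl-1,3-dioxolane-4-carboxylate
Product: 8 methyl (4S)-2-(4-methoxyphenyl)-1,3-dioxolane-4-carboxylate (both C2 epimers)
Conditions: 4-MeOC6H4CH(OMe)2, CSA (cat.), toluene, 50 °C, reduced pressure
Reagents that add atoms: 4-methoxybenzaldehyde dimethyl acetal, COC(OC)c1ccc(OC)cc1
Why: Acid-catalysed transacetalisation, driven by removal of volatile 2,2-dimethoxypropane, exchanges the acetonide for the aryl acetal needed later without touching the purchased C4 stereocentre.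

Step 3
Reactants: 8 methyl (4S)-2-(4-methoxyphenyl)-1,3-dioxolane-4-carboxylate
Product: 10 1-[(4S)-2-(4-methoxyphenyl)-1,3-dioxolan-4-yl]ethan-1-one, via Weinreb amide 9 (not isolated)
Conditions: MeNH(OMe)·HCl, MeMgCl (5 equiv), THF, −20 → 0 °C
Reagents that add atoms: methylmagnesium chloride, C[Mg]Cl
Why: One-pot Weinreb ketone synthesis, in which the magnesium amide converts the ester to the Weinreb amide and its chelated tetrahedral adduct with MeMgCl collapses to the methyl ketone only on work-up, so there is no over-addition and no epimerisation at C4.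

Step 4
Reactants: 10 1-[(4S)-2-(4-methoxyphenyl)-1,3-dioxolan-4-yl]ethan-1-one; 11 3,3-diethoxyprop-1-yne
Product: 13 (2S)-5,5-diethoxy-2-[(4S)-2-(4-methoxyphenyl)-1,3-dioxolan-4-yl]pent-3-yn-2-ol, via alkynylmagnesium bromide 12 (not isolated)
Conditions: 11, EtMgBr, THF, 0 °C → rt; then 10, THF, −78 → −20 °C
Reagents that add atoms: none
Why: Cram-chelate Grignard addition, in which magnesium bridges the ketone oxygen and the C4 acetal oxygen so that the alkynyl group enters from the face of the C4 hydrogen and sets the C5 tertiary carbinol as S.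

Step 5
Reactants: 13 (2S)-5,5-diethoxy-2-[(4S)-2-(4-methoxyphenyl)-1,3-dioxolan-4-yl]pent-3-yn-2-ol
Product: 14 (4S)-4-[(2S)-5,5-diethoxy-2-[(triethylsilyl)oxy]pent-3-yn-2-yl]-2-(4-methoxyphenyl)-1,3-dioxolane
Conditions: Et3SiCl, imidazole, DMAP (cat.), DMF, 40 °C
Reagents that add atoms: chlorotriethylsilane, CC[Si](Cl)(CC)CC
Why: Silylation of the tertiary propargylic alcohol (triflate-free, so the diethyl acetal survives) blocks competing chelation by this oxygen in step 9 and protects it to the end.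

Step 6
Reactants: 14 (4S)-4-[(2S)-5,5-diethoxy-2-[(triethylsilyl)oxy]pent-3-yn-2-yl]-2-(4-methoxyphenyl)-1,3-dioxolane
Product: 15 (2S,3S)-6,6-diethoxy-2-[(4-methoxyphenyl)methoxy]-3-methyl-3-[(triethylsilyl)oxy]hex-4-yn-1-ol
Conditions: iBu2AlH (3 equiv), CH2Cl2, −78 → −20 °C
Reagents that add atoms: none
Why: Regioselective reductive acetal opening, in which the aluminium hydride binds the less hindered primary acetal oxygen and reduces the aryl-stabilised oxocarbenium ion, leaves the PMB ether on the secondary C4 oxygen and converges both acetal epimers.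

Step 7
Reactants: 15 (2S,3S)-6,6-diethoxy-2-[(4-methoxyphenyl)methoxy]-3-methyl-3-[(triethylsilyl)oxy]hex-4-yn-1-ol
Product: 16 (2S,3S,4Z)-6,6-diethoxy-2-[(4-methoxyphenyl)methoxy]-3-methyl-3-[(triethylsilyl)oxy]hex-4-en-1-ol
Conditions: H2 (1 atm), Pd/CaCO3 poisoned with Pb(OAc)2, quinoline, EtOAc, rt
Reagents that add atoms: none
Why: Lindlar semi-hydrogenation delivers H2 syn on the poisoned palladium surface and stops at the (Z)-alkene that becomes C6=C7.

Step 8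
Reactants: 16 (2S,3S,4Z)-6,6-diethoxy-2-[(4-methoxyphenyl)methoxy]-3-methyl-3-[(triethylsilyl)oxy]hex-4-en-1-ol
Product: 17 (2R,3S,4Z)-6,6-diethoxy-2-[(4-methoxyphenyl)methoxy]-3-methyl-3-[(triethylsilyl)oxy]hex-4-enal
Conditions: Dess–Martin periodinane, NaHCO3, CH2Cl2, 0 °C → rt
Reagents that add atoms: none
Why: Buffered Dess–Martin oxidation gives the α-alkoxy aldehyde without epimerising C4 (the descriptor changes to R only because the priorities change).

Step 9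
Reactants: 17 (2R,3S,4Z)-6,6-diethoxy-2-[(4-methoxyphenyl)methoxy]-3-methyl-3-[(triethylsilyl)oxy]hex-4-enal; 6 (1Z)-1-iodo-2,6-dimethylhepta-1,5-diene
Product: 21 (2Z,4S,5S,6R,7Z)-1,1-diethoxy-5-[(4-methoxyphenyl)methoxy]-4,8,12-trimethyl-4-[(triethylsilyl)oxy]trideca-2,7,11-trien-6-yl 1H-imidazole-1-carboxylate, via alkenyllithium 18 (not isolated), via alkenylmagnesium bromide 19 (not isolated), via magnesium alkoxide 20 (not isolated)
Conditions: 6, t-BuLi (2 equiv), Et2O, −78 °C; MgBr2·OEt2; then 17, MgBr2·OEt2, CH2Cl2, −78 °C; then CDI, THF, −78 °C → rt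
Reagents that add atoms: 1,1'-carbonyldiimidazole, O=C(n1ccnc1)n1ccnc1
Why: Cram-chelate addition, in which MgBr2 bridges the aldehyde and PMB-ether oxygens so the (Z)-alkenyl Grignard (made from 6 with retention) attacks anti to the bulky C5 group and gives the 3R (syn) carbinol, whose alkoxide is acylated in the same flask by CDI.

Step 10
Reactants: 21 (2Z,4S,5S,6R,7Z)-1,1-diethoxy-5-[(4-methoxyphenyl)methoxy]-4,8,12-trimethyl-4-[(triethylsilyl)oxy]trideca-2,7,11-trien-6-yl 1H-imidazole-1-carboxylate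
Product: 23 (4R,5S)-4-[(1Z)-2,6-dimethylhepta-1,5-dien-1-yl]-5-[(2S,3Z)-5,5-diethoxy-2-[(triethylsilyl)oxy]pent-3-en-2-yl]-1,3-dioxolan-2-one, via hydroxy imidazolide 22 (not isolated)
Conditions: DDQ, CH2Cl2/pH 7 buffer (10:1), 0 °C → rt; then Et3N (cat.), rt
Reagents that add atoms: none
Why: Oxidative PMB cleavage by DDQ frees the C4 hydroxyl, which closes onto the neighbouring acyl imidazole (intramolecular transcarbonylation) to give the trans cyclic carbonate with both stereocentres untouched.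

Step 11
Reactants: 23 (4R,5S)-4-[(1Z)-2,6-dimethylhepta-1,5-dien-1-yl]-5-[(2S,3Z)-5,5-diethoxy-2-[(triethylsilyl)oxy]pent-3-en-2-yl]-1,3-dioxolan-2-one
Product: 25 (4S,7S)-7-[(2S,3Z)-5,5-diethoxy-2-[(triethylsilyl)oxy]pent-3-en-2-yl]-4-methyl-4-(4-methylpent-3-en-1-yl)-4,7-dihydrooxepin-2(3H)-one, via ketene acetal 24 (not isolated)
Conditions: Cp2TiMe2 (2 equiv), toluene, 110 °C, dark
Reagents that add atoms: dimethyltitanocene Cp2TiMe2, C[Ti](C)(C1C=CC=C1)C1C=CC=C1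
Why: Petasis methylenation gives the 2-methylene-1,3-dioxolane, whose [3,3]-sigmatropic Claisen rearrangement through the only tether-allowed chair-like transition state forms C1–C11, transfers chirality from C3 (R) across the (Z)-alkene to the S quaternary centre C1, and leaves the new C2=C3 bond necessarily cis in the seven-membered lactone.

Step 12
Reactants: 25 (4S,7S)-7-[(2S,3Z)-5,5-diethoxy-2-[(triethylsilyl)oxy]pent-3-en-2-yl]-4-methyl-4-(4-methylpent-3-en-1-yl)-4,7-dihydrooxepin-2(3H)-one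
Product: 26 (4S,7S)-7-[(2S,3Z)-5,5-diethoxy-2-[(triethylsilyl)oxy]pent-3-en-2-yl]-4-methyl-4-(4-methylpent-3-en-1-yl)-2,3,4,7-tetrahydrooxepin-2-ol (both anomers)
Conditions: iBu2AlH (1.1 equiv), CH2Cl2, −78 °C
Reagents that add atoms: none
Why: Partial hydride reduction of the lactone stops at the aluminium hemiacetal at −78 °C and gives the lactol, a masked C10 aldehyde with the C4 hydroxyl attached.

Step 13
Reactants: 26 (4S,7S)-7-[(2S,3Z)-5,5-diethoxy-2-[(triethylsilyl)oxy]pent-3-en-2-yl]-4-methyl-4-(4-methylpent-3-en-1-yl)-2,3,4,7-tetrahydrooxepin-2-ol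
Product: 27 methyl (2Z,5S,6Z,8S,9S,10Z)-12,12-diethoxy-8-hydroxy-2-iodo-5,9-dimethyl-5-(4-methylpent-3-en-1-yl)-9-[(triethylsilyl)oxy]dodeca-2,6,10-trienoate
Conditions: Ph3P=CHCO2Me, NIS, CH2Cl2, −20 °C, 20 min; then 26, −20 °C → rt
Reagents that add atoms: methyl (triphenylphosphoranylidene)acetate, COC(=O)C=P(c1ccccc1)(c1ccccc1)c1ccccc1; N-iodosuccinimide, O=C1CCC(=O)N1I
Why: Wittig olefination of the ring-opened hydroxy aldehyde with the stabilised α-iodo ylide puts the ester trans to the chain, giving the (Z)-2-iodoenoate in which iodine is cis to C11 as the later C8–C9 bond must be.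

Step 14
Reactants: 27 methyl (2Z,5S,6Z,8S,9S,10Z)-12,12-diethoxy-8-hydroxy-2-iodo-5,9-dimethyl-5-(4-methylpent-3-en-1-yl)-9-[(triethylsilyl)oxy]dodeca-2,6,10-trienoate
Product: 28 (2Z,5S,6Z,8S,9S,10Z)-12,12-diethoxy-2-iodo-5,9-dimethyl-5-(4-methylpent-3-en-1-yl)-9-[(triethylsilyl)oxy]dodeca-2,6,10-triene-1,8-diol
Conditions: iBu2AlH (3.5 equiv), CH2Cl2, −78 °C
Reagents that add atoms: none
Why: 1,2-Reduction of the enoate by the aluminium hydride gives the 2-iodoallylic alcohol (the future hydroxymethyl group) and leaves the vinyl iodide and the acetal intact at −78 °C.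

Step 15
Reactants: 28 (2Z,5S,6Z,8S,9S,10Z)-12,12-diethoxy-2-iodo-5,9-dimethyl-5-(4-methylpent-3-en-1-yl)-9-[(triethylsilyl)oxy]dodeca-2,6,10-triene-1,8-diol
Product: 29 (2Z,5S,6Z,8S,9S,10Z)-1-[(tert-butyldimethylsilyl)oxy]-12,12-diethoxy-2-iodo-5,9-dimethyl-5-(4-methylpent-3-en-1-yl)-9-[(triethylsilyl)oxy]dodeca-2,6,10-trien-8-ol
Conditions: t-BuMe2SiCl (1.1 equiv), imidazole, CH2Cl2, 0 °C
Reagents that add atoms: tert-butylchlorodimethylsilane, CC(C)(C)[Si](C)(C)Cl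
Why: Silylation is selective for the unhindered primary allylic hydroxyl over the secondary C4 hydroxyl, which is flanked by a quaternary carbon.

Step 16
Reactants: 29 (2Z,5S,6Z,8S,9S,10Z)-1-[(tert-butyldimethylsilyl)oxy]-12,12-diethoxy-2-iodo-5,9-dimethyl-5-(4-methylpent-3-en-1-yl)-9-[(triethylsilyl)oxy]dodeca-2,6,10-trien-8-ol; 30 3-methylbut-2-enoyl chloride
Product: 31 (2Z,5S,6Z,8S,9S,10Z)-1-[(tert-butyldimethylsilyl)oxy]-12,12-diethoxy-2-iodo-5,9-dimethyl-5-(4-methylpent-3-en-1-yl)-9-[(triethylsilyl)oxy]dodeca-2,6,10-trien-8-yl 3-methylbut-2-enoate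
Conditions: pyridine, DMAP (cat.), CH2Cl2, 0 °C → rt
Reagents that add atoms: none
Why: DMAP-catalysed acylation of the only free hydroxyl installs the senecioate at C4 with retention, and pyridine rather than a trialkylamine avoids deconjugation of the acyl group through a vinylketene.

Step 17
Reactants: 31 (2Z,5S,6Z,8S,9S,10Z)-1-[(tert-butyldimethylsilyl)oxy]-12,12-diethoxy-2-iodo-5,9-dimethyl-5-(4-methylpent-3-en-1-yl)-9-[(triethylsilyl)oxy]dodeca-2,6,10-trien-8-yl 3-methylbut-2-enoate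
Product: 32 (2Z,4S,5S,6Z,8S,10Z)-12-[(tert-butyldimethylsilyl)oxy]-11-iodo-4,8-dimethyl-8-(4-methylpent-3-en-1-yl)-1-oxo-4-[(triethylsilyl)oxy]dodeca-2,6,10-trien-5-yl 3-methylbut-2-enoate
Conditions: PPTS (cat.), acetone/H2O (10:1), rt
Reagents that add atoms: water, O
Why: Mild acid-catalysed acetal hydrolysis unmasks the (Z)-enal (C8) under conditions that the silyl ethers and the ester tolerate, and the quaternary γ-carbon prevents enolisation.

Step 18
Reactants: 32 (2Z,4S,5S,6Z,8S,10Z)-12-[(tert-butyldimethylsilyl)oxy]-11-iodo-4,8-dimethyl-8-(4-methylpent-3-en-1-yl)-1-oxo-4-[(triethylsilyl)oxy]dodeca-2,6,10-trien-5-yl 3-methylbut-2-enoate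
Product: 33 (1S,2Z,4S,6Z,9Z,11S)-7-{[(tert-butyldimethylsilyl)oxy]methyl}-8-hydroxy-4,11-dimethyl-4-(4-methylpent-3-en-1-yl)-11-[(triethylsilyl)oxy]cycloundeca-2,6,9-trien-1-yl 3-methylbut-2-enoate (both C8 epimers)
Conditions: CrCl2 (10 equiv), NiCl2 (2 mol %), DMSO/THF (3:1), rt, 0.003 M, slow addition
Reagents that add atoms: none
Why: Nozaki–Hiyama–Kishi macrocyclisation, in which the alkenylchromium species formed from the vinyl iodide adds chemoselectively to the aldehyde under high dilution, closes the 11-membered ring with retention of the C9=C10 geometry, the three cis alkenes pre-organising the chain.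

Step 19
Reactants: 33 (1S,2Z,4S,6Z,9Z,11S)-7-{[(tert-butyldimethylsilyl)oxy]methyl}-8-hydroxy-4,11-dimethyl-4-(4-methylpent-3-en-1-yl)-11-[(triethylsilyl)oxy]cycloundeca-2,6,9-trien-1-yl 3-methylbut-2-enoate
Product: 34 (1S,2Z,4S,6Z,9Z,11S)-7-{[(tert-butyldimethylsilyl)oxy]methyl}-4,11-dimethyl-4-(4-methylpent-3-en-1-yl)-8-oxo-11-[(triethylsilyl)oxy]cycloundeca-2,6,9-trien-1-yl 3-methylbut-2-enoate
Conditions: Dess–Martin periodinane, NaHCO3, CH2Cl2, 0 °C
Reagents that add atoms: none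
Why: Dess–Martin oxidation of the doubly allylic alcohol gives the cross-conjugated dienone and removes the uncontrolled C8 centre.

Step 20
Reactants: 34 (1S,2Z,4S,6Z,9Z,11S)-7-{[(tert-butyldimethylsilyl)oxy]methyl}-4,11-dimethyl-4-(4-methylpent-3-en-1-yl)-8-oxo-11-[(triethylsilyl)oxy]cycloundeca-2,6,9-trien-1-yl 3-methylbut-2-enoate
Product: 35 (1S,2Z,4S,6Z,9Z,11S)-11-hydroxy-7-(hydroxymethyl)-4,11-dimethyl-4-(4-methylpent-3-en-1-yl)-8-oxocycloundeca-2,6,9-trien-1-yl 3-methylbut-2-enoate (CNP0230506.5)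
Conditions: HF·pyridine, pyridine, THF, 0 °C → rt
Reagents that add atoms: none
Why: Buffered fluoride desilylation (Si–F bond formation) cleaves the primary TBS and tertiary TES ethers without touching the senecioate or the dienone.

## Compound list

1 | 5-bromo-2-methylpent-2-ene | CC(C)=CCCBr | starting material
2 | propyne | CC#C | starting material
3 | (4-methylpent-3-en-1-yl)magnesium bromide | CC(C)=CCC[Mg]Br | intermediate
4 | (4-methylpent-3-en-1-yl)copper | CC(C)=CCC[Cu] | intermediate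
5 | [(1Z)-2,6-dimethylhepta-1,5-dien-1-yl]copper | CC(C)=CCC/C(C)=C\[Cu] | intermediate
6 | (1Z)-1-iodo-2,6-dimethylhepta-1,5-diene | CC(C)=CCC/C(C)=C\I | intermediate
7 | methyl (4S)-2,2-dimethyl-1,3-dioxolane-4-carboxylate | CC1(C)OC[C@H](O1)C(=O)OC | starting material
8 | methyl (4S)-2-(4-methoxyphenyl)-1,3-dioxolane-4-carboxylate (both C2 epimers) | COc1ccc(cc1)C1OC[C@H](O1)C(=O)OC | intermediate
9 | (4S)-N-methoxy-2-(4-methoxyphenyl)-N-methyl-1,3-dioxolane-4-carboxamide | COc1ccc(cc1)C1OC[C@H](O1)C(=O)N(C)OC | intermediate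
10 | 1-[(4S)-2-(4-methoxyphenyl)-1,3-dioxolan-4-yl]ethan-1-one | COc1ccc(cc1)C1OC[C@H](O1)C(C)=O | intermediate
11 | 3,3-diethoxyprop-1-yne | C#CC(OCC)OCC | starting material
12 | (3,3-diethoxyprop-1-yn-1-yl)magnesium bromide | CCOC(OCC)C#C[Mg]Br | intermediate
13 | (2S)-5,5-diethoxy-2-[(4S)-2-(4-methoxyphenyl)-1,3-dioxolan-4-yl]pent-3-yn-2-ol | COc1ccc(cc1)C1OC[C@H](O1)[C@@](C)(O)C#CC(OCC)OCC | intermediate
14 | (4S)-4-[(2S)-5,5-diethoxy-2-[(triethylsilyl)oxy]pent-3-yn-2-yl]-2-(4-methoxyphenyl)-1,3-dioxolane | COc1ccc(cc1)C1OC[C@H](O1)[C@@](C)(O[Si](CC)(CC)CC)C#CC(OCC)OCC | intermediate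
15 | (2S,3S)-6,6-diethoxy-2-[(4-methoxyphenyl)methoxy]-3-methyl-3-[(triethylsilyl)oxy]hex-4-yn-1-ol | OC[C@H](OCc1ccc(OC)cc1)[C@@](C)(O[Si](CC)(CC)CC)C#CC(OCC)OCC | intermediate
16 | (2S,3S,4Z)-6,6-diethoxy-2-[(4-methoxyphenyl)methoxy]-3-methyl-3-[(triethylsilyl)oxy]hex-4-en-1-ol | OC[C@H](OCc1ccc(OC)cc1)[C@@](C)(O[Si](CC)(CC)CC)/C=C\C(OCC)OCC | intermediate
17 | (2R,3S,4Z)-6,6-diethoxy-2-[(4-methoxyphenyl)methoxy]-3-methyl-3-[(triethylsilyl)oxy]hex-4-enal | O=C[C@H](OCc1ccc(OC)cc1)[C@@](C)(O[Si](CC)(CC)CC)/C=C\C(OCC)OCC | intermediate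
18 | [(1Z)-2,6-dimethylhepta-1,5-dien-1-yl]lithium | CC(C)=CCC/C(C)=C\[Li] | intermediate
19 | [(1Z)-2,6-dimethylhepta-1,5-dien-1-yl]magnesium bromide | CC(C)=CCC/C(C)=C\[Mg]Br | intermediate
20 | bromomagnesium (2Z,4S,5S,6R,7Z)-1,1-diethoxy-5-[(4-methoxyphenyl)methoxy]-4,8,12-trimethyl-4-[(triethylsilyl)oxy]trideca-2,7,11-trien-6-olate | CC(C)=CCC/C(C)=C\[C@@H](O[Mg]Br)[C@H](OCc1ccc(OC)cc1)[C@@](C)(O[Si](CC)(CC)CC)/C=C\C(OCC)OCC | intermediate
21 | (2Z,4S,5S,6R,7Z)-1,1-diethoxy-5-[(4-methoxyphenyl)methoxy]-4,8,12-trimethyl-4-[(triethylsilyl)oxy]trideca-2,7,11-trien-6-yl 1H-imidazole-1-carboxylate | CC(C)=CCC/C(C)=C\[C@@H](OC(=O)n1ccnc1)[C@H](OCc1ccc(OC)cc1)[C@@](C)(O[Si](CC)(CC)CC)/C=C\C(OCC)OCC | intermediate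
22 | (2Z,4S,5S,6R,7Z)-1,1-diethoxy-5-hydroxy-4,8,12-trimethyl-4-[(triethylsilyl)oxy]trideca-2,7,11-trien-6-yl 1H-imidazole-1-carboxylate | CC(C)=CCC/C(C)=C\[C@@H](OC(=O)n1ccnc1)[C@H](O)[C@@](C)(O[Si](CC)(CC)CC)/C=C\C(OCC)OCC | intermediate
23 | (4R,5S)-4-[(1Z)-2,6-dimethylhepta-1,5-dien-1-yl]-5-[(2S,3Z)-5,5-diethoxy-2-[(triethylsilyl)oxy]pent-3-en-2-yl]-1,3-dioxolan-2-one | CC(C)=CCC/C(C)=C\[C@H]1OC(=O)O[C@@H]1[C@@](C)(O[Si](CC)(CC)CC)/C=C\C(OCC)OCC | intermediate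
24 | (4R,5S)-4-[(1Z)-2,6-dimethylhepta-1,5-dien-1-yl]-5-[(2S,3Z)-5,5-diethoxy-2-[(triethylsilyl)oxy]pent-3-en-2-yl]-2-methylidene-1,3-dioxolane | CC(C)=CCC/C(C)=C\[C@H]1OC(=C)O[C@@H]1[C@@](C)(O[Si](CC)(CC)CC)/C=C\C(OCC)OCC | intermediate
25 | (4S,7S)-7-[(2S,3Z)-5,5-diethoxy-2-[(triethylsilyl)oxy]pent-3-en-2-yl]-4-methyl-4-(4-methylpent-3-en-1-yl)-4,7-dihydrooxepin-2(3H)-one | CC(C)=CCC[C@]1(C)/C=C\[C@H](OC(=O)C1)[C@@](C)(O[Si](CC)(CC)CC)/C=C\C(OCC)OCC | intermediate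
26 | (4S,7S)-7-[(2S,3Z)-5,5-diethoxy-2-[(triethylsilyl)oxy]pent-3-en-2-yl]-4-methyl-4-(4-methylpent-3-en-1-yl)-2,3,4,7-tetrahydrooxepin-2-ol (both anomers) | CC(C)=CCC[C@]1(C)/C=C\[C@H](OC(O)C1)[C@@](C)(O[Si](CC)(CC)CC)/C=C\C(OCC)OCC | intermediate
27 | methyl (2Z,5S,6Z,8S,9S,10Z)-12,12-diethoxy-8-hydroxy-2-iodo-5,9-dimethyl-5-(4-methylpent-3-en-1-yl)-9-[(triethylsilyl)oxy]dodeca-2,6,10-trienoate | CC(C)=CCC[C@@](C)(C/C=C(\I)C(=O)OC)/C=C\[C@H](O)[C@@](C)(O[Si](CC)(CC)CC)/C=C\C(OCC)OCC | intermediate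
28 | (2Z,5S,6Z,8S,9S,10Z)-12,12-diethoxy-2-iodo-5,9-dimethyl-5-(4-methylpent-3-en-1-yl)-9-[(triethylsilyl)oxy]dodeca-2,6,10-triene-1,8-diol | CC(C)=CCC[C@@](C)(C/C=C(\I)CO)/C=C\[C@H](O)[C@@](C)(O[Si](CC)(CC)CC)/C=C\C(OCC)OCC | intermediate
29 | (2Z,5S,6Z,8S,9S,10Z)-1-[(tert-butyldimethylsilyl)oxy]-12,12-diethoxy-2-iodo-5,9-dimethyl-5-(4-methylpent-3-en-1-yl)-9-[(triethylsilyl)oxy]dodeca-2,6,10-trien-8-ol | CC(C)=CCC[C@@](C)(C/C=C(\I)CO[Si](C)(C)C(C)(C)C)/C=C\[C@H](O)[C@@](C)(O[Si](CC)(CC)CC)/C=C\C(OCC)OCC | intermediate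
30 | 3-methylbut-2-enoyl chloride | CC(C)=CC(Cl)=O | starting material
31 | (2Z,5S,6Z,8S,9S,10Z)-1-[(tert-butyldimethylsilyl)oxy]-12,12-diethoxy-2-iodo-5,9-dimethyl-5-(4-methylpent-3-en-1-yl)-9-[(triethylsilyl)oxy]dodeca-2,6,10-trien-8-yl 3-methylbut-2-enoate | CC(C)=CCC[C@@](C)(C/C=C(\I)CO[Si](C)(C)C(C)(C)C)/C=C\[C@H](OC(=O)C=C(C)C)[C@@](C)(O[Si](CC)(CC)CC)/C=C\C(OCC)OCC | intermediate
32 | (2Z,4S,5S,6Z,8S,10Z)-12-[(tert-butyldimethylsilyl)oxy]-11-iodo-4,8-dimethyl-8-(4-methylpent-3-en-1-yl)-1-oxo-4-[(triethylsilyl)oxy]dodeca-2,6,10-trien-5-yl 3-methylbut-2-enoate | CC(C)=CCC[C@@](C)(C/C=C(\I)CO[Si](C)(C)C(C)(C)C)/C=C\[C@H](OC(=O)C=C(C)C)[C@@](C)(O[Si](CC)(CC)CC)/C=C\C=O | intermediate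
33 | (1S,2Z,4S,6Z,9Z,11S)-7-{[(tert-butyldimethylsilyl)oxy]methyl}-8-hydroxy-4,11-dimethyl-4-(4-methylpent-3-en-1-yl)-11-[(triethylsilyl)oxy]cycloundeca-2,6,9-trien-1-yl 3-methylbut-2-enoate (both C8 epimers) | CC(C)=CCC[C@]1(C)/C=C\[C@H](OC(=O)C=C(C)C)[C@@](C)(O[Si](CC)(CC)CC)/C=C\C(O)/C(CO[Si](C)(C)C(C)(C)C)=C\C1 | intermediate
34 | (1S,2Z,4S,6Z,9Z,11S)-7-{[(tert-butyldimethylsilyl)oxy]methyl}-4,11-dimethyl-4-(4-methylpent-3-en-1-yl)-8-oxo-11-[(triethylsilyl)oxy]cycloundeca-2,6,9-trien-1-yl 3-methylbut-2-enoate | CC(C)=CCC[C@]1(C)/C=C\[C@H](OC(=O)C=C(C)C)[C@@](C)(O[Si](CC)(CC)CC)/C=C\C(=O)/C(CO[Si](C)(C)C(C)(C)C)=C\C1 | intermediate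
35 | (1S,2Z,4S,6Z,9Z,11S)-11-hydroxy-7-(hydroxymethyl)-4,11-dimethyl-4-(4-methylpent-3-en-1-yl)-8-oxocycloundeca-2,6,9-trien-1-yl 3-methylbut-2-enoate (CNP0230506.5) | CC(C)=CCC[C@]1(C)/C=C\[C@H](OC(=O)C=C(C)C)[C@@](C)(O)/C=C\C(=O)/C(CO)=C\C1 | target

## Step count and risks

Total steps: 20. Longest linear sequence: 19 steps (7 → 35, steps 2–20); step 1 is a one-step side branch that joins at step 9.

Steps most likely to fail:

Step 11 (methylenation–Claisen on a five-membered carbonate). The bicyclic transition state is more strained than in the six- and seven-membered cases, the product lactone 25 can itself be methylenated, and the allylic C3–O bond can ionise. The fallback generates the same ketene acetal without titanium, by selenoxide elimination under basic conditions. It sets out from carbonate 23: K2CO3 in MeOH gives the diol (2Z,4S,5S,6R,7Z)-1,1-diethoxy-4,8,12-trimethyl-4-[(triethylsilyl)oxy]trideca-2,7,11-triene-5,6-diol F2. Acetalisation with PhSeCH2CH(OEt)2 (PPTS, toluene, reflux) gives the 2-[(phenylselanyl)methyl]-1,3-dioxolane F3. NaIO4/NaHCO3 in aqueous MeOH gives the selenoxide F4, which on heating with DBU in xylene eliminates to ketene acetal 24 and rearranges, coming back to the route at lactone 25.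

Step 18 (macrocyclisation). The (Z)-enal can isomerise or oligomerise before the 11-membered ring closes. The fallback forms the same C8–C9 bond by acyl substitution instead of carbonyl addition, which also makes step 19 unnecessary. It sets out from enal 32: NaClO2/NaH2PO4/2-methylbut-2-ene gives the (2Z)-enoic acid F5. EtSH/EDC/DMAP gives the S-ethyl thioester F6. Zinc insertion into the C–I bond (Zn, LiCl, THF) gives the alkenylzinc iodide F7, and PdCl2(PPh3)2 under high dilution effects an intramolecular Fukuyama ketone coupling, coming back at ketone 34.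

Step 4 (C5 carbinol). Chelation through an acetal oxygen may be weaker than through a simple ether, which would erode or invert the selectivity. The fallback reverses the order in which the two carbon groups reach C5, so that Felkin–Anh (non-chelation) control leads to the same alcohol. It sets out from ester 8: conversion to Weinreb amide 9 (here isolated; MeNH(OMe)·HCl, iPrMgCl) and addition of the lithium acetylide of 11 give the ynone 4,4-diethoxy-1-[(4S)-2-(4-methoxyphenyl)-1,3-dioxolan-4-yl]but-2-yn-1-one F1. Addition of non-chelating MeTi(OiPr)3 (Et2O, −40 °C) then comes back to the route at alcohol 13.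

Further compounds
F1 | step 4 | 4,4-diethoxy-1-[(4S)-2-(4-methoxyphenyl)-1,3-dioxolan-4-yl]but-2-yn-1-one | COc1ccc(cc1)C1OC[C@H](O1)C(=O)C#CC(OCC)OCC
F2 | step 11 | (2Z,4S,5S,6R,7Z)-1,1-diethoxy-4,8,12-trimethyl-4-[(triethylsilyl)oxy]trideca-2,7,11-triene-5,6-diol | CC(C)=CCC/C(C)=C\[C@@H](O)[C@H](O)[C@@](C)(O[Si](CC)(CC)CC)/C=C\C(OCC)OCC
F3 | step 11 | (4R,5S)-4-[(1Z)-2,6-dimethylhepta-1,5-dien-1-yl]-5-[(2S,3Z)-5,5-diethoxy-2-[(triethylsilyl)oxy]pent-3-en-2-yl]-2-[(phenylselanyl)methyl]-1,3-dioxolane | CC(C)=CCC/C(C)=C\[C@H]1OC(C[Se]c2ccccc2)O[C@@H]1[C@@](C)(O[Si](CC)(CC)CC)/C=C\C(OCC)OCC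
F4 | step 11 | (4R,5S)-4-[(1Z)-2,6-dimethylhepta-1,5-dien-1-yl]-5-[(2S,3Z)-5,5-diethoxy-2-[(triethylsilyl)oxy]pent-3-en-2-yl]-2-[(phenylseleninyl)methyl]-1,3-dioxolane | CC(C)=CCC/C(C)=C\[C@H]1OC(C[Se](=O)c2ccccc2)O[C@@H]1[C@@](C)(O[Si](CC)(CC)CC)/C=C\C(OCC)OCC
F5 | step 18 | (2Z,4S,5S,6Z,8S,10Z)-12-[(tert-butyldimethylsilyl)oxy]-11-iodo-4,8-dimethyl-5-[(3-methylbut-2-enoyl)oxy]-8-(4-methylpent-3-en-1-yl)-4-[(triethylsilyl)oxy]dodeca-2,6,10-trienoic acid | CC(C)=CCC[C@@](C)(C/C=C(\I)CO[Si](C)(C)C(C)(C)C)/C=C\[C@H](OC(=O)C=C(C)C)[C@@](C)(O[Si](CC)(CC)CC)/C=C\C(O)=O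
F6 | step 18 | S-ethyl (2Z,4S,5S,6Z,8S,10Z)-12-[(tert-butyldimethylsilyl)oxy]-11-iodo-4,8-dimethyl-5-[(3-methylbut-2-enoyl)oxy]-8-(4-methylpent-3-en-1-yl)-4-[(triethylsilyl)oxy]dodeca-2,6,10-trienethioate | CC(C)=CCC[C@@](C)(C/C=C(\I)CO[Si](C)(C)C(C)(C)C)/C=C\[C@H](OC(=O)C=C(C)C)[C@@](C)(O[Si](CC)(CC)CC)/C=C\C(=O)SCC
F7 | step 18 | alkenylzinc iodide of F6 (zinc in place of the vinylic iodine, same alkene geometry) | CC(C)=CCC[C@@](C)(C/C=C(\[Zn]I)CO[Si](C)(C)C(C)(C)C)/C=C\[C@H](OC(=O)C=C(C)C)[C@@](C)(O[Si](CC)(CC)CC)/C=C\C(=O)SCC
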